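**Retrosynthetic overview**

1. Target 21 is cut last at C6–C7 (germacrane numbering: C6 = lactone O–CH, C7 = ring-fusion CH, C11/C12/C13 = methylene-lactone carbons, C4=C5 = Z ring alkene, C3 = OAc carbon, C9 = O-angelate carbon, C10 = CH–CH3). The acyclic (Z)-enal/allylic bromide 18 gives 21 by a CrCl2-mediated 2-(methoxycarbonyl)allylation–lactonisation that closes the ten-membered carbocycle first and the γ-lactone second in one operation, sets C6 and C7, and has both esters already in place.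
2. Enabling feature: the O–C6H–C7H–C11(=C13H2)–C12(=O)O array, a homoallylic alkoxide/acrylate retron whose C6–C7 bond is shared by the ten-membered ring and the five-membered lactone; C6 is also allylic to the (Z)-C4=C5 alkene, so it can be an enal carbonyl.
3. 18 comes from the C7 aldehyde 14 and methyl propiolate (vinylalumination, then SN2' bromination); the C6 enal is released from a TBS ether at the end.
4. 14 comes from the (Z)-enone 10 (CBS reduction sets C3, then acetate); 10 comes from terminal alkene 8, CO and (Z)-vinyl iodide 4 by hydroboration/carbonylative Suzuki–Miyaura coupling (bonds C2–C3 and C3–C4).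
5. 8 comes from 3-[(4-methoxybenzyl)oxy]propanal 5 and an (E)-crotylborane (C9 and C10, anti), then angelic acid; 4 comes from but-2-yn-1-ol 1.

Key step: step 14

Remark: aldehyde 5 is taken as a commercial compound (otherwise one oxidation from the commercial alcohol); "angelate" means the (2Z)-2-methylbut-2-enoate.

**Route**

Step 1
Reactants: 1 but-2-yn-1-ol
Product: 3 (2Z)-3-iodobut-2-en-1-ol, via oxaaluminate 2 (not isolated)
Conditions: NaAlH2(OCH2CH2OMe)2 (1.05 equiv), THF, 0 °C to rt; then iodine, −78 to 0 °C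
Reagents that add atoms: iodine, [I][I]
Why: Hydroxyl-directed trans-hydroalumination of the propargylic alcohol places hydride on C2 and aluminium on C3 inside a five-membered oxaaluminate, and iodinolysis of the carbon–aluminium bond with retention should give only the (Z)-iodoalkene whose geometry later becomes the cis ring alkene.

Step 2
Reactants: 3 (2Z)-3-iodobut-2-en-1-ol
Product: 4 tert-butyl{[(2Z)-3-iodobut-2-en-1-yl]oxy}dimethylsilane
Conditions: TBSCl, imidazole, CH2Cl2, 0 °C to rt
Reagents that add atoms: tert-butyldimethylsilyl chloride, CC(C)(C)[Si](C)(C)Cl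
Why: Standard silyl ether formation on a primary alcohol masks the future C6 oxygen until the end of the route.

Step 3
Reactants: 5 3-[(4-methoxybenzyl)oxy]propanal
Product: 7 (3S,4R)-1-[(4-methoxybenzyl)oxy]-4-methylhex-5-en-3-ol, via borinate ester 6 (not isolated)
Conditions: trans-2-butene, KOt-Bu, n-BuLi, THF, −78 to −45 °C; (+)-Ipc2BOMe, −78 °C; BF3·OEt2; then 5, −78 °C; NaOH, H2O2, rt
Reagents that add atoms: trans-2-butene, C/C=C/C
Why: Brown crotylboration proceeds through a closed Zimmerman–Traxler chair, so the E geometry of the crotylborane should give the anti C9/C10 pair, and the isopinocampheyl groups derived from (−)-α-pinene should direct the crotyl group to the Re face of the aldehyde, giving (3S,4R).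

Step 4
Reactants: 7 (3S,4R)-1-[(4-methoxybenzyl)oxy]-4-methylhex-5-en-3-ol
Product: 8 (3S,4R)-1-[(4-methoxybenzyl)oxy]-4-methylhex-5-en-3-yl (2Z)-2-methylbut-2-enoate
Conditions: angelic acid, 2,4,6-Cl3C6H2COCl, Et3N, toluene, rt; then 7, 80 °C
Reagents that add atoms: angelic acid, C/C=C(/C)C(=O)O
Why: Yamaguchi esterification through the mixed 2,4,6-trichlorobenzoic anhydride acylates the hindered secondary alcohol without a nucleophilic catalyst, which should avoid isomerisation of the angelate to the tiglate.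

Step 5
Reactants: 8 (3S,4R)-1-[(4-methoxybenzyl)oxy]-4-methylhex-5-en-3-yl (2Z)-2-methylbut-2-enoate; 4 tert-butyl{[(2Z)-3-iodobut-2-en-1-yl]oxy}dimethylsilane
Product: 10 (3S,4R,8Z)-10-[(tert-butyldimethylsilyl)oxy]-1-[(4-methoxybenzyl)oxy]-4,8-dimethyl-7-oxodec-8-en-3-yl (2Z)-2-methylbut-2-enoate, via alkylborane 9 (not isolated)
Conditions: 9-BBN, THF, 0 °C to rt; then 4, Pd(PPh3)4 (5 mol %), K3PO4, CO (1 atm), THF/benzene, rt
Reagents that add atoms: carbon monoxide, [C-]#[O+]
Why: Anti-Markovnikov hydroboration of the only terminal alkene is followed by a carbonylative B-alkyl Suzuki–Miyaura coupling (oxidative addition of zerovalent palladium to the carbon–iodine bond with retention, CO insertion to the acylpalladium, transmetalation from the alkylborate, reductive elimination), which should forge C2–C3 and C3–C4 in one flask and keep the Z geometry.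

Step 6
Reactants: 10 (3S,4R,8Z)-10-[(tert-butyldimethylsilyl)oxy]-1-[(4-methoxybenzyl)oxy]-4,8-dimethyl-7-oxodec-8-en-3-yl (2Z)-2-methylbut-2-enoate
Product: 11 (3S,4R,7S,8Z)-10-[(tert-butyldimethylsilyl)oxy]-7-hydroxy-1-[(4-methoxybenzyl)oxy]-4,8-dimethyldec-8-en-3-yl (2Z)-2-methylbut-2-enoate
Conditions: (R)-2-methyl-CBS-oxazaborolidine [(3aR)-1-methyl-3,3-diphenyltetrahydro-1H,3H-pyrrolo[1,2-c][1,3,2]oxazaborole] (0.2 equiv), catecholborane, toluene, −78 °C
Reagents that add atoms: none
Why: In this Corey–Bakshi–Shibata reduction the α-methyl alkenyl group acts as the large and the CH2 chain as the small ketone substituent, so the (R)-oxazaborolidine should deliver hydride to the face that gives the (S)-allylic alcohol at C3, with 1,2-selectivity and without touching the esters.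

Step 7
Reactants: 11 (3S,4R,7S,8Z)-10-[(tert-butyldimethylsilyl)oxy]-7-hydroxy-1-[(4-methoxybenzyl)oxy]-4,8-dimethyldec-8-en-3-yl (2Z)-2-methylbut-2-enoate
Product: 12 (3S,4R,7S,8Z)-7-acetoxy-10-[(tert-butyldimethylsilyl)oxy]-1-[(4-methoxybenzyl)oxy]-4,8-dimethyldec-8-en-3-yl (2Z)-2-methylbut-2-enoate
Conditions: Ac2O, pyridine, DMAP (cat.), CH2Cl2, 0 °C
Reagents that add atoms: acetic anhydride, CC(=O)OC(C)=O
Why: Routine DMAP-catalysed acetylation of the secondary allylic alcohol installs the C3 acetate of the target.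

Step 8
Reactants: 12 (3S,4R,7S,8Z)-7-acetoxy-10-[(tert-butyldimethylsilyl)oxy]-1-[(4-methoxybenzyl)oxy]-4,8-dimethyldec-8-en-3-yl (2Z)-2-methylbut-2-enoate
Product: 13 (3S,4R,7S,8Z)-7-acetoxy-10-[(tert-butyldimethylsilyl)oxy]-1-hydroxy-4,8-dimethyldec-8-en-3-yl (2Z)-2-methylbut-2-enoate
Conditions: DDQ, CH2Cl2/pH 7 buffer, 0 °C
Reagents that add atoms: none
Why: Oxidative cleavage of the 4-methoxybenzyl ether by DDQ (hydride abstraction to the oxocarbenium ion, then hydrolysis) should leave the silyl ether, both esters and the alkenes untouched.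

Step 9
Reactants: 13 (3S,4R,7S,8Z)-7-acetoxy-10-[(tert-butyldimethylsilyl)oxy]-1-hydroxy-4,8-dimethyldec-8-en-3-yl (2Z)-2-methylbut-2-enoate
Product: 14 (3S,4R,7S,8Z)-7-acetoxy-10-[(tert-butyldimethylsilyl)oxy]-4,8-dimethyl-1-oxodec-8-en-3-yl (2Z)-2-methylbut-2-enoate
Conditions: Dess–Martin periodinane, NaHCO3, CH2Cl2, 0 °C; used crude
Reagents that add atoms: none
Why: Dess–Martin oxidation under buffered, non-basic conditions should give the β-acyloxy aldehyde without β-elimination of the angelate or acyl migration.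

Step 10
Reactants: 14 (3S,4R,7S,8Z)-7-acetoxy-10-[(tert-butyldimethylsilyl)oxy]-4,8-dimethyl-1-oxodec-8-en-3-yl (2Z)-2-methylbut-2-enoate
Product: 15 methyl (5S,6R,9S,10Z)-9-acetoxy-12-[(tert-butyldimethylsilyl)oxy]-3-hydroxy-6,10-dimethyl-2-methylidene-5-{[(2Z)-2-methylbut-2-enoyl]oxy}dodec-10-enoate (both C3 epimers)
Conditions: methyl propiolate, i-Bu2AlH, HMPA, THF, 0 °C; then 14, 0 °C to rt
Reagents that add atoms: methyl propiolate, C#CC(=O)OC
Why: In this vinylalumination, conjugate hydroalumination of methyl propiolate gives the α-aluminoacrylate, which adds to the aldehyde as a base-free equivalent of the Morita–Baylis–Hillman reaction and so should spare the β-angeloyloxy group; the new carbinol stereocentre is inconsequential because step 11 erases it.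

Step 11
Reactants: 15 methyl (5S,6R,9S,10Z)-9-acetoxy-12-[(tert-butyldimethylsilyl)oxy]-3-hydroxy-6,10-dimethyl-2-methylidene-5-{[(2Z)-2-methylbut-2-enoyl]oxy}dodec-10-enoate
Product: 16 methyl (2Z,5S,6R,9S,10Z)-9-acetoxy-2-(bromomethyl)-12-[(tert-butyldimethylsilyl)oxy]-6,10-dimethyl-5-{[(2Z)-2-methylbut-2-enoyl]oxy}dodeca-2,10-dienoate
Conditions: NBS, Me2S, CH2Cl2, 0 °C; then 15, 0 °C to rt
Reagents that add atoms: N-bromosuccinimide, O=C1CCC(=O)N1Br
Why: Activation of the allylic alcohol as an alkoxysulfonium ion (Corey–Kim-type reagent from NBS and Me2S) and SN2' attack of bromide should give the conjugated, thermodynamically favoured (Z)-2-(bromomethyl)enoate and remove the C7 stereocentre.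

Step 12
Reactants: 16 methyl (2Z,5S,6R,9S,10Z)-9-acetoxy-2-(bromomethyl)-12-[(tert-butyldimethylsilyl)oxy]-6,10-dimethyl-5-{[(2Z)-2-methylbut-2-enoyl]oxy}dodeca-2,10-dienoate
Product: 17 methyl (2Z,5S,6R,9S,10Z)-9-acetoxy-2-(bromomethyl)-12-hydroxy-6,10-dimethyl-5-{[(2Z)-2-methylbut-2-enoyl]oxy}dodeca-2,10-dienoate
Conditions: HF (48% aq), MeCN, 0 °C
Reagents that add atoms: none
Why: Acidic fluoride desilylation cleaves the primary allylic silyl ether quickly and, with no amine or basic nucleophile present, should not touch the allylic bromide or the esters.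

Step 13
Reactants: 17 methyl (2Z,5S,6R,9S,10Z)-9-acetoxy-2-(bromomethyl)-12-hydroxy-6,10-dimethyl-5-{[(2Z)-2-methylbut-2-enoyl]oxy}dodeca-2,10-dienoate
Product: 18 methyl (2Z,5S,6R,9S,10Z)-9-acetoxy-2-(bromomethyl)-6,10-dimethyl-5-{[(2Z)-2-methylbut-2-enoyl]oxy}-12-oxododeca-2,10-dienoate
Conditions: Dess–Martin periodinane, NaHCO3, CH2Cl2, 0 °C; filtered through silica and used at once
Reagents that add atoms: none
Why: Dess–Martin oxidation of the (Z)-allylic alcohol under buffered conditions should give the (Z)-enal without Z/E isomerisation.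

Step 14
Reactants: 18 methyl (2Z,5S,6R,9S,10Z)-9-acetoxy-2-(bromomethyl)-6,10-dimethyl-5-{[(2Z)-2-methylbut-2-enoyl]oxy}-12-oxododeca-2,10-dienoate
Product: 21 (3aS,5S,6R,9S,10Z,11aR)-9-acetoxy-6,10-dimethyl-3-methylidene-2-oxo-2,3,3a,4,5,6,7,8,9,11a-decahydrocyclodeca[b]furan-5-yl (2Z)-2-methylbut-2-enoate (CNP0173235.1), via allylchromium 19 (not isolated), via chromium alkoxide 20 (not isolated)
Conditions: CrCl2 (8 equiv), THF/DMF (10:1), 25 °C, 18 added over 12 h by syringe pump (final 2 mM); aq. NH4Cl work-up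
Reagents that add atoms: none
Why: Two equivalents of CrCl2 reduce the allylic carbon–bromine bond by sequential single-electron transfer to the 2-(methoxycarbonyl)allylchromium species 19 (trivalent chromium), which adds through its γ-carbon C7 to the enal carbonyl C6 in a six-membered Zimmerman–Traxler chair, and the chromium alkoxide 20 then acylates on the adjacent methyl ester with loss of methoxide. The closest known reaction type is the intramolecular Nozaki–Hiyama–Kishi (Barbier-type) 2-(alkoxycarbonyl)allylation with in situ lactonisation used to close medium-ring α-methylene-γ-butyrolactones. The ten-membered carbocycle closes by 10-exo-trig carbonyl addition (C7 to C6) and the γ-lactone by 5-exo-trig acyl substitution (the C6 oxygen to C12). The anti C6/C7 relationship, hence the trans-fused lactone, should follow from the chair in which both ring arms (the C5 alkenyl group on the aldehyde and the C8 methylene on the allyl terminus) are pseudo-equatorial, a geometry available because the allylchromium terminus equilibrates by 1,3-metallotropy faster than the slow ring closure (Curtin–Hammett). The absolute sense (6R,7S) is left to the substrate: the C9 angelate and C10 methyl next to the allyl terminus should take pseudo-equatorial sites on the forming ring, and the rigid (Z)-C4=C5 unit with its (3S)-acetate restricts the approach of the enal face. The step needs intramolecular over intermolecular addition and 1,2- over conjugate addition, secured by slow addition at about 2 mM and by the oxophilic σ-allylchromium, which should leave the acetate, the angelate and the acrylate untouched.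

**Compound list**

1 | but-2-yn-1-ol | CC#CCO | starting material
2 | sodium cyclic (Z)-alkenyl alkoxyaluminate from 1 (five-membered oxaaluminate, two 2-methoxyethoxy ligands) | CC1=CCO[Al-]1(OCCOC)OCCOC.[Na+] | intermediate
3 | (2Z)-3-iodobut-2-en-1-ol | C/C(I)=C/CO | intermediate
4 | tert-butyl{[(2Z)-3-iodobut-2-en-1-yl]oxy}dimethylsilane | C/C(I)=C/CO[Si](C)(C)C(C)(C)C | intermediate
5 | 3-[(4-methoxybenzyl)oxy]propanal | O=CCCOCc1ccc(OC)cc1 | starting material
6 | diisopinocampheylborinate ester of 7 | C=C[C@@H](C)[C@@H](OB([C@H]1C[C@H]2C[C@@H]([C@@H]1C)C2(C)C)[C@H]1C[C@H]2C[C@@H]([C@@H]1C)C2(C)C)CCOCc1ccc(OC)cc1 | intermediate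
7 | (3S,4R)-1-[(4-methoxybenzyl)oxy]-4-methylhex-5-en-3-ol | C=C[C@@H](C)[C@@H](O)CCOCc1ccc(OC)cc1 | intermediate
8 | (3S,4R)-1-[(4-methoxybenzyl)oxy]-4-methylhex-5-en-3-yl (2Z)-2-methylbut-2-enoate | C=C[C@@H](C)[C@@H](OC(=O)/C(C)=C\C)CCOCc1ccc(OC)cc1 | intermediate
9 | B-alkyl-9-borabicyclo[3.3.1]nonane from 8 (boron on the former terminal alkene carbon) | B1(CC[C@@H](C)[C@@H](OC(=O)/C(C)=C\C)CCOCc2ccc(OC)cc2)C2CCCC1CCC2 | intermediate
10 | (3S,4R,8Z)-10-[(tert-butyldimethylsilyl)oxy]-1-[(4-methoxybenzyl)oxy]-4,8-dimethyl-7-oxodec-8-en-3-yl (2Z)-2-methylbut-2-enoate | CC(C)(C)[Si](C)(C)OC/C=C(/C)C(=O)CC[C@@H](C)[C@@H](OC(=O)/C(C)=C\C)CCOCc1ccc(OC)cc1 | intermediate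
11 | (3S,4R,7S,8Z)-10-[(tert-butyldimethylsilyl)oxy]-7-hydroxy-1-[(4-methoxybenzyl)oxy]-4,8-dimethyldec-8-en-3-yl (2Z)-2-methylbut-2-enoate | CC(C)(C)[Si](C)(C)OC/C=C(/C)[C@@H](O)CC[C@@H](C)[C@@H](OC(=O)/C(C)=C\C)CCOCc1ccc(OC)cc1 | intermediate
12 | (3S,4R,7S,8Z)-7-acetoxy-10-[(tert-butyldimethylsilyl)oxy]-1-[(4-methoxybenzyl)oxy]-4,8-dimethyldec-8-en-3-yl (2Z)-2-methylbut-2-enoate | CC(C)(C)[Si](C)(C)OC/C=C(/C)[C@@H](OC(C)=O)CC[C@@H](C)[C@@H](OC(=O)/C(C)=C\C)CCOCc1ccc(OC)cc1 | intermediate
13 | (3S,4R,7S,8Z)-7-acetoxy-10-[(tert-butyldimethylsilyl)oxy]-1-hydroxy-4,8-dimethyldec-8-en-3-yl (2Z)-2-methylbut-2-enoate | CC(C)(C)[Si](C)(C)OC/C=C(/C)[C@@H](OC(C)=O)CC[C@@H](C)[C@@H](OC(=O)/C(C)=C\C)CCO | intermediate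
14 | (3S,4R,7S,8Z)-7-acetoxy-10-[(tert-butyldimethylsilyl)oxy]-4,8-dimethyl-1-oxodec-8-en-3-yl (2Z)-2-methylbut-2-enoate | CC(C)(C)[Si](C)(C)OC/C=C(/C)[C@@H](OC(C)=O)CC[C@@H](C)[C@@H](OC(=O)/C(C)=C\C)CC=O | intermediate
15 | methyl (5S,6R,9S,10Z)-9-acetoxy-12-[(tert-butyldimethylsilyl)oxy]-3-hydroxy-6,10-dimethyl-2-methylidene-5-{[(2Z)-2-methylbut-2-enoyl]oxy}dodec-10-enoate (both C3 epimers) | CC(C)(C)[Si](C)(C)OC/C=C(/C)[C@@H](OC(C)=O)CC[C@@H](C)[C@@H](OC(=O)/C(C)=C\C)CC(O)C(=C)C(=O)OC | intermediate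
16 | methyl (2Z,5S,6R,9S,10Z)-9-acetoxy-2-(bromomethyl)-12-[(tert-butyldimethylsilyl)oxy]-6,10-dimethyl-5-{[(2Z)-2-methylbut-2-enoyl]oxy}dodeca-2,10-dienoate | CC(C)(C)[Si](C)(C)OC/C=C(/C)[C@@H](OC(C)=O)CC[C@@H](C)[C@@H](OC(=O)/C(C)=C\C)C/C=C(\CBr)C(=O)OC | intermediate
17 | methyl (2Z,5S,6R,9S,10Z)-9-acetoxy-2-(bromomethyl)-12-hydroxy-6,10-dimethyl-5-{[(2Z)-2-methylbut-2-enoyl]oxy}dodeca-2,10-dienoate | OC/C=C(/C)[C@@H](OC(C)=O)CC[C@@H](C)[C@@H](OC(=O)/C(C)=C\C)C/C=C(\CBr)C(=O)OC | intermediate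
18 | methyl (2Z,5S,6R,9S,10Z)-9-acetoxy-2-(bromomethyl)-6,10-dimethyl-5-{[(2Z)-2-methylbut-2-enoyl]oxy}-12-oxododeca-2,10-dienoate | O=C/C=C(/C)[C@@H](OC(C)=O)CC[C@@H](C)[C@@H](OC(=O)/C(C)=C\C)C/C=C(\CBr)C(=O)OC | intermediate
19 | 2-(methoxycarbonyl)allylchromium dichloride from 18 (configurationally labile at the allyl double bond) | O=C/C=C(/C)[C@@H](OC(C)=O)CC[C@@H](C)[C@@H](OC(=O)/C(C)=C\C)CC=C(C[Cr](Cl)Cl)C(=O)OC | intermediate
20 | dichlorochromium alkoxide of the ten-membered (6R,7S)-hydroxy methyl ester | COC(=O)C(=C)[C@H]1[C@H](O[Cr](Cl)Cl)/C=C(/C)[C@@H](OC(C)=O)CC[C@@H](C)[C@@H](OC(=O)/C(C)=C\C)C1 | intermediate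
21 | (3aS,5S,6R,9S,10Z,11aR)-9-acetoxy-6,10-dimethyl-3-methylidene-2-oxo-2,3,3a,4,5,6,7,8,9,11a-decahydrocyclodeca[b]furan-5-yl (2Z)-2-methylbut-2-enoate (CNP0173235.1) | C=C1C(=O)O[C@@H]2/C=C(/C)[C@@H](OC(C)=O)CC[C@@H](C)[C@@H](OC(=O)/C(C)=C\C)C[C@@H]12 | target

**Step count and risks**

Total step count: 14. Longest linear sequence: 12 steps (steps 3 to 14, from aldehyde 5); the two-step branch to iodide 4 joins in step 5.

Steps most likely to fail:

1. Step 14. The ring-closing addition may show poor facial selectivity or the wrong syn/anti sense, since both depend on remote stereocentres and on equilibration of the allylchromium, and oligomerisation may compete with closure.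

2. Step 5. Direct (non-carbonylative) coupling or protodeboronation may outrun CO insertion, and the (Z)-enone may isomerise under palladium. The fallback sets out from 8 and returns at 10. Linear-selective hydroformylation of 8 (Rh(acac)(CO)2, BIPHEPHOS, CO/H2, toluene, 60 °C) would give the aldehyde F1. Nozaki–Hiyama–Kishi coupling of F1 with iodide 4 (CrCl2, NiCl2 cat., DMSO) would give the allylic alcohol F2 as a mixture of C7 epimers. Dess–Martin oxidation of F2 would then give 10.

3. Step 10. β-Elimination of the angelate from the β-acyloxy aldehyde, or acyl transfer, may compete with carbonyl addition under the Lewis-acidic organoaluminium conditions. The fallback sets out from 14 and returns at 15. Aldol addition of the lithium enolate of methyl 3-(phenylselanyl)propanoate (LiN(i-Pr)2, THF, −78 °C) to 14 would give the β-hydroxy ester F3. Oxidation with H2O2 (CH2Cl2, pyridine, 0 °C) and syn-elimination of the selenoxide would then unveil the acrylate of 15.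

**Further compounds**

F1 | step 5 | (3S,4R)-1-[(4-methoxybenzyl)oxy]-4-methyl-7-oxoheptan-3-yl (2Z)-2-methylbut-2-enoate | O=CCC[C@@H](C)[C@@H](OC(=O)/C(C)=C\C)CCOCc1ccc(OC)cc1
F2 | step 5 | (3S,4R,8Z)-10-[(tert-butyldimethylsilyl)oxy]-7-hydroxy-1-[(4-methoxybenzyl)oxy]-4,8-dimethyldec-8-en-3-yl (2Z)-2-methylbut-2-enoate (both C7 epimers) | CC(C)(C)[Si](C)(C)OC/C=C(/C)C(O)CC[C@@H](C)[C@@H](OC(=O)/C(C)=C\C)CCOCc1ccc(OC)cc1
F3 | step 10 | methyl (5S,6R,9S,10Z)-9-acetoxy-12-[(tert-butyldimethylsilyl)oxy]-3-hydroxy-6,10-dimethyl-5-{[(2Z)-2-methylbut-2-enoyl]oxy}-2-[(phenylselanyl)methyl]dodec-10-enoate (mixture of C2/C3 isomers) | CC(C)(C)[Si](C)(C)OC/C=C(/C)[C@@H](OC(C)=O)CC[C@@H](C)[C@@H](OC(=O)/C(C)=C\C)CC(O)C(C[Se]c1ccccc1)C(=O)OC
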